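**Retrosynthetic overview**

- The target is reached by hydrogenolysis of its octabenzyl ether; every phenol and the flavonol 3-OH are carried as benzyl ethers throughout.
- Key disconnection: the C4–C4a bond of ring C of the flavan. Ring C is closed last by a cationic Friedel–Crafts closure of an open-chain aryl ether, which is made in the same flask by opening a temporary trans-oxirane (C2–C3, a ring absent from the target) at C2 with 3-(benzyloxy)phenol (O1–C2, inversion).
- Enabling feature: C4 is a diarylmethine carbon on the pyrogallol ring, whose O-3′ (ortho) and O-5′ (para) stabilise positive charge at C4, while C4a of the resorcinol-derived ring A is para to O-7 and ortho to O-1. The 2,3-trans-3,4-trans array maps onto anti opening of a trans-epoxide followed by an all-equatorial chair closure.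
- The epoxy alcohol comes from asymmetric epoxidation and reduction of an E-enone, itself a Claisen–Schmidt product of a 2′-acetylflavonol and 3,4-bis(benzyloxy)benzaldehyde; the acetyl group comes from an aryl bromide by Stille coupling.
- Order of ring formation: flavonol pyranone ring (Claisen–Schmidt, Algar–Flynn–Oyamada), then the temporary oxirane, then flavan ring C (key step).

Key step: step 9

Remark on the chemistry: C2, C3, C4, C4a and O1 refer to the flavan unit of the target and primed numbers to the pyrogallol ring; 3,4,5-tris(benzyloxy)benzaldehyde is taken as purchasable, and the carbinol configuration created in step 8 is of no consequence because that carbon is ionised in step 9.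

Step 1
Reactants: 1 3,4,5-tris(benzyloxy)benzaldehyde
Product: 2 3,4,5-tris(benzyloxy)-2-bromobenzaldehyde
Conditions: NBS, MeCN, 23 °C
Reagents that add atoms: N-bromosuccinimide, O=C1CCC(=O)N1Br
Why: Electrophilic aromatic bromination; C2 and C6 are equivalent and each lies ortho and para to a benzyloxy group, so a single monobromide is expected.

Step 2
Reactants: 2 3,4,5-tris(benzyloxy)-2-bromobenzaldehyde; 3 1-[4-(benzyloxy)-2-hydroxyphenyl]ethanone
Product: 4 (E)-1-[4-(benzyloxy)-2-hydroxyphenyl]-3-[3,4,5-tris(benzyloxy)-2-bromophenyl]prop-2-en-1-one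
Conditions: KOH (aq.), EtOH/THF, 23 °C
Reagents that add atoms: none
Why: Claisen–Schmidt aldol condensation of the methyl ketone with a non-enolisable aldehyde; dehydration gives the conjugated E-enone.

Step 3
Reactants: 4 (E)-1-[4-(benzyloxy)-2-hydroxyphenyl]-3-[3,4,5-tris(benzyloxy)-2-bromophenyl]prop-2-en-1-one
Product: 6 7-(benzyloxy)-2-[3,4,5-tris(benzyloxy)-2-bromophenyl]-3-hydroxy-4H-chromen-4-one, via dihydroflavonol 5 (not isolated)
Conditions: H2O2 (30 % aq.), NaOH, MeOH/THF, 0 to 23 °C
Reagents that add atoms: hydrogen peroxide, OO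
Why: Algar–Flynn–Oyamada reaction: alkaline peroxide oxidises the enone, the phenoxide closes the pyranone ring 6-endo at the benzylic carbon to the dihydroflavonol, and this is oxidised on to the flavonol; a ketone ring without a 6′-substituent favours flavonol over aurone.

Step 4
Reactants: 6 7-(benzyloxy)-2-[3,4,5-tris(benzyloxy)-2-bromophenyl]-3-hydroxy-4H-chromen-4-one
Product: 7 3,7-bis(benzyloxy)-2-[3,4,5-tris(benzyloxy)-2-bromophenyl]-4H-chromen-4-one
Conditions: BnBr, K2CO3, DMF, 23 °C
Reagents that add atoms: benzyl bromide, BrCc1ccccc1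
Why: Williamson O-alkylation of the acidic flavonol 3-OH, which masks it against the bases and oxidants that follow.

Step 5
Reactants: 7 3,7-bis(benzyloxy)-2-[3,4,5-tris(benzyloxy)-2-bromophenyl]-4H-chromen-4-one
Product: 9 2-[2-acetyl-3,4,5-tris(benzyloxy)phenyl]-3,7-bis(benzyloxy)-4H-chromen-4-one, via 1-ethoxyvinyl arene 8 (not isolated)
Conditions: tributyl(1-ethoxyvinyl)stannane, Pd2(dba)3 (cat.), XPhos, CsF, 1,4-dioxane, 100 °C; then 1 M HCl, THF, 23 °C
Reagents that add atoms: tributyl(1-ethoxyvinyl)stannane, CCCC[Sn](CCCC)(CCCC)C(=C)OCC; water, O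
Why: Stille coupling with an acetyl anion equivalent, using a bulky electron-rich biarylphosphine and fluoride activation for the di-ortho-substituted bromide; mild acid hydrolysis of the enol ether then releases the methyl ketone.

Step 6
Reactants: 9 2-[2-acetyl-3,4,5-tris(benzyloxy)phenyl]-3,7-bis(benzyloxy)-4H-chromen-4-one; 10 3,4-bis(benzyloxy)benzaldehyde
Product: 11 (E)-3-[3,4-bis(benzyloxy)phenyl]-1-{2,3,4-tris(benzyloxy)-6-[3,7-bis(benzyloxy)-4-oxo-4H-chromen-2-yl]phenyl}prop-2-en-1-one
Conditions: KOH (aq.), EtOH/THF, 23 °C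
Reagents that add atoms: none
Why: Claisen–Schmidt condensation of the only enolisable ketone with a non-enolisable aldehyde gives the E-enone; the 3-alkoxychromone should tolerate cold dilute alkali.

Step 7
Reactants: 11 (E)-3-[3,4-bis(benzyloxy)phenyl]-1-{2,3,4-tris(benzyloxy)-6-[3,7-bis(benzyloxy)-4-oxo-4H-chromen-2-yl]phenyl}prop-2-en-1-one
Product: 12 [(2R,3S)-3-(3,4-bis(benzyloxy)phenyl)oxiran-2-yl]{2,3,4-tris(benzyloxy)-6-[3,7-bis(benzyloxy)-4-oxo-4H-chromen-2-yl]phenyl}methanone
Conditions: La(O-iPr)3 (10 mol %), (S)-BINOL, Ph3As=O, TBHP, 4 Å MS, THF, 23 °C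
Reagents that add atoms: tert-butyl hydroperoxide, CC(C)(C)OO
Why: Catalytic asymmetric nucleophilic epoxidation (Weitz–Scheffer type): the La–BINOL–Ph3As=O complex delivers tert-butyl peroxide to one face of the β-carbon of the E-enone and ring closure gives the trans-oxirane, the (S)-BINOL complex being the one expected, by analogy with chalcone, to give the (2R,3S)-epoxy ketone, while the tetrasubstituted vinylogous-ester C=C of the chromone is too hindered and too electron-rich to react.

Step 8
Reactants: 12 [(2R,3S)-3-(3,4-bis(benzyloxy)phenyl)oxiran-2-yl]{2,3,4-tris(benzyloxy)-6-[3,7-bis(benzyloxy)-4-oxo-4H-chromen-2-yl]phenyl}methanone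
Product: 13 (S)-[(2S,3S)-3-(3,4-bis(benzyloxy)phenyl)oxiran-2-yl]{2,3,4-tris(benzyloxy)-6-[3,7-bis(benzyloxy)-4-oxo-4H-chromen-2-yl]phenyl}methanol (anti epoxy alcohol)
Conditions: NaBH4, THF/MeOH, −20 °C
Reagents that add atoms: none
Why: NaBH4 1,2-reduction of the aryl ketone, far faster at −20 °C than attack on the vinylogous-ester carbonyl of the chromone; addition should favour the anti (erythro) alcohol drawn, and the new carbinol centre is inconsequential because it is ionised in step 9.

Step 9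
Reactants: 13 (S)-[(2S,3S)-3-(3,4-bis(benzyloxy)phenyl)oxiran-2-yl]{2,3,4-tris(benzyloxy)-6-[3,7-bis(benzyloxy)-4-oxo-4H-chromen-2-yl]phenyl}methanol; 14 3-(benzyloxy)phenol
Product: 16 2-{2-[(2R,3S,4S)-7-(benzyloxy)-2-[3,4-bis(benzyloxy)phenyl]-3-hydroxy-3,4-dihydro-2H-chromen-4-yl]-3,4,5-tris(benzyloxy)phenyl}-3,7-bis(benzyloxy)-4H-chromen-4-one, via aryloxy diol 15 (not isolated)
Conditions: 14 (1.1 equiv), Cs2CO3 (0.2 equiv), 1,4-dioxane, 80 °C; then same flask, 0 °C, (CF3)2CHOH (HFIP), TfOH (0.6 equiv)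
Reagents that add atoms: none
Why: Caesium 3-(benzyloxy)phenoxide opens the oxirane at C2, the benzylic carbon para to the 4-benzyloxy group of the catechol ring, by SN2 with inversion (strain release of a ring that is not in the target), giving the anti aryloxy diol 15 with O1–C2 in place; acidification in HFIP then ionises the benzylic C4–OH to a cation stabilised by the ortho 3′- and para 5′-benzyloxy groups of the pyrogallol ring, and the tethered resorcinol ring attacks it through C4a. Both halves are known reaction types, namely aryloxide opening of aryl-substituted 2,3-epoxy alcohols at the benzylic carbon and dehydrative intramolecular Friedel–Crafts alkylation of electron-rich benzylic alcohols to 4-arylchromans, and the step merely runs them in one flask. Ring C closes as a six-membered ring by electrophilic aromatic substitution on the benzylic cation (formally 6-exo-tet at C4, with the arene as internal π-nucleophile). C2 is set by the inversion (trans-epoxide plus anti opening gives anti O1/O3, the 2,3-trans flavan), C3 is carried through unchanged, and C4 is set in the ring closure: the cation adopts the conformer with H-3 eclipsing the bulky aryl group (least A(1,3) strain) and closes through a chair-like transition state with the 2-aryl, 3-hydroxy and 4-aryl groups all equatorial, so that either C4 epimer of 15 should converge on the 3,4-trans (4S) product. The step needs aryloxide attack at C2 rather than at C3 or after Payne migration (secured by benzylic activation, by the di-ortho-substituted aryl group that shields the other end, and by the phenol-buffered medium that keeps alkoxide concentration low), ionisation at C4 rather than at the C2–OAr bond (alcohol versus aryl ether, two oxygen donors versus one), closure para rather than ortho to the benzyloxy group of ring A (sterics), and closure faster than a pinacol-type hydride shift (short tether to an arene activated by two oxygen substituents).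

Step 10
Reactants: 16 2-{2-[(2R,3S,4S)-7-(benzyloxy)-2-[3,4-bis(benzyloxy)phenyl]-3-hydroxy-3,4-dihydro-2H-chromen-4-yl]-3,4,5-tris(benzyloxy)phenyl}-3,7-bis(benzyloxy)-4H-chromen-4-one
Product: 17 2-{2-[(2R,3S,4S)-2-(3,4-dihydroxyphenyl)-3,7-dihydroxy-3,4-dihydro-2H-chromen-4-yl]-3,4,5-trihydroxyphenyl}-3,7-dihydroxy-4H-chromen-4-one
Conditions: H2 (1 atm), Pd(OH)2/C, THF/MeOH, 23 °C
Reagents that add atoms: none
Why: Hydrogenolysis of the eight O-benzyl groups; the cyclic benzylic C2–O1 ether, the diarylmethine C4–H and the pyranone should survive these mild conditions, so no stereocentre is touched.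

**Compound list**

1 | 3,4,5-tris(benzyloxy)benzaldehyde | O=Cc1cc(OCc2ccccc2)c(OCc2ccccc2)c(OCc2ccccc2)c1 | starting material
2 | 3,4,5-tris(benzyloxy)-2-bromobenzaldehyde | O=Cc1cc(OCc2ccccc2)c(OCc2ccccc2)c(OCc2ccccc2)c1Br | intermediate
3 | 1-[4-(benzyloxy)-2-hydroxyphenyl]ethanone | CC(=O)c1ccc(OCc2ccccc2)cc1O | starting material
4 | (E)-1-[4-(benzyloxy)-2-hydroxyphenyl]-3-[3,4,5-tris(benzyloxy)-2-bromophenyl]prop-2-en-1-one | O=C(/C=C/c1cc(OCc2ccccc2)c(OCc2ccccc2)c(OCc2ccccc2)c1Br)c1ccc(OCc2ccccc2)cc1O | intermediate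
5 | rac-trans-7-(benzyloxy)-2-[3,4,5-tris(benzyloxy)-2-bromophenyl]-3-hydroxychroman-4-one (dihydroflavonol, racemic) | O=C1c2ccc(OCc3ccccc3)cc2OC(c2cc(OCc3ccccc3)c(OCc3ccccc3)c(OCc3ccccc3)c2Br)C1O | intermediate (not isolated)
6 | 7-(benzyloxy)-2-[3,4,5-tris(benzyloxy)-2-bromophenyl]-3-hydroxy-4H-chromen-4-one | O=c1c(O)c(-c2cc(OCc3ccccc3)c(OCc3ccccc3)c(OCc3ccccc3)c2Br)oc2cc(OCc3ccccc3)ccc12 | intermediate
7 | 3,7-bis(benzyloxy)-2-[3,4,5-tris(benzyloxy)-2-bromophenyl]-4H-chromen-4-one | O=c1c(OCc2ccccc2)c(-c2cc(OCc3ccccc3)c(OCc3ccccc3)c(OCc3ccccc3)c2Br)oc2cc(OCc3ccccc3)ccc12 | intermediate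
8 | 3,7-bis(benzyloxy)-2-[3,4,5-tris(benzyloxy)-2-(1-ethoxyvinyl)phenyl]-4H-chromen-4-one | O=c1c(OCc2ccccc2)c(-c2cc(OCc3ccccc3)c(OCc3ccccc3)c(OCc3ccccc3)c2C(=C)OCC)oc2cc(OCc3ccccc3)ccc12 | intermediate (not isolated)
9 | 2-[2-acetyl-3,4,5-tris(benzyloxy)phenyl]-3,7-bis(benzyloxy)-4H-chromen-4-one | O=c1c(OCc2ccccc2)c(-c2cc(OCc3ccccc3)c(OCc3ccccc3)c(OCc3ccccc3)c2C(C)=O)oc2cc(OCc3ccccc3)ccc12 | intermediate
10 | 3,4-bis(benzyloxy)benzaldehyde | O=Cc1ccc(OCc2ccccc2)c(OCc2ccccc2)c1 | starting material
11 | (E)-3-[3,4-bis(benzyloxy)phenyl]-1-{2,3,4-tris(benzyloxy)-6-[3,7-bis(benzyloxy)-4-oxo-4H-chromen-2-yl]phenyl}prop-2-en-1-one | O=c1c(OCc2ccccc2)c(-c2cc(OCc3ccccc3)c(OCc3ccccc3)c(OCc3ccccc3)c2C(=O)/C=C/c2ccc(OCc3ccccc3)c(OCc3ccccc3)c2)oc2cc(OCc3ccccc3)ccc12 | intermediate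
12 | [(2R,3S)-3-(3,4-bis(benzyloxy)phenyl)oxiran-2-yl]{2,3,4-tris(benzyloxy)-6-[3,7-bis(benzyloxy)-4-oxo-4H-chromen-2-yl]phenyl}methanone | O=c1c(OCc2ccccc2)c(-c2cc(OCc3ccccc3)c(OCc3ccccc3)c(OCc3ccccc3)c2C(=O)[C@@H]4O[C@H]4c2ccc(OCc3ccccc3)c(OCc3ccccc3)c2)oc2cc(OCc3ccccc3)ccc12 | intermediate
13 | (S)-[(2S,3S)-3-(3,4-bis(benzyloxy)phenyl)oxiran-2-yl]{2,3,4-tris(benzyloxy)-6-[3,7-bis(benzyloxy)-4-oxo-4H-chromen-2-yl]phenyl}methanol (anti epoxy alcohol) | O=c1c(OCc2ccccc2)c(-c2cc(OCc3ccccc3)c(OCc3ccccc3)c(OCc3ccccc3)c2[C@H](O)[C@@H]4O[C@H]4c2ccc(OCc3ccccc3)c(OCc3ccccc3)c2)oc2cc(OCc3ccccc3)ccc12 | intermediate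
14 | 3-(benzyloxy)phenol | Oc1cccc(OCc2ccccc2)c1 | starting material
15 | 2-{2-[(1S,2S,3R)-3-[3-(benzyloxy)phenoxy]-3-[3,4-bis(benzyloxy)phenyl]-1,2-dihydroxypropyl]-3,4,5-tris(benzyloxy)phenyl}-3,7-bis(benzyloxy)-4H-chromen-4-one | O=c1c(OCc2ccccc2)c(-c2cc(OCc3ccccc3)c(OCc3ccccc3)c(OCc3ccccc3)c2[C@H](O)[C@H](O)[C@H](Oc4cccc(OCc3ccccc3)c4)c2ccc(OCc3ccccc3)c(OCc3ccccc3)c2)oc2cc(OCc3ccccc3)ccc12 | intermediate (not isolated)
16 | 2-{2-[(2R,3S,4S)-7-(benzyloxy)-2-[3,4-bis(benzyloxy)phenyl]-3-hydroxy-3,4-dihydro-2H-chromen-4-yl]-3,4,5-tris(benzyloxy)phenyl}-3,7-bis(benzyloxy)-4H-chromen-4-one | O=c1c(OCc2ccccc2)c(-c2cc(OCc3ccccc3)c(OCc3ccccc3)c(OCc3ccccc3)c2[C@@H]2c3ccc(OCc4ccccc4)cc3O[C@H](c3ccc(OCc4ccccc4)c(OCc4ccccc4)c3)[C@H]2O)oc2cc(OCc3ccccc3)ccc12 | intermediate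
17 | 2-{2-[(2R,3S,4S)-2-(3,4-dihydroxyphenyl)-3,7-dihydroxy-3,4-dihydro-2H-chromen-4-yl]-3,4,5-trihydroxyphenyl}-3,7-dihydroxy-4H-chromen-4-one | O=c1c(O)c(-c2cc(O)c(O)c(O)c2[C@@H]2c3ccc(O)cc3O[C@H](c3ccc(O)c(O)c3)[C@H]2O)oc2cc(O)ccc12 | target

**Step count and risks**

Total step count: 10. Longest linear sequence: 10 steps (1 to 17); compounds 3, 10 and 14 are purchased and enter directly.

The three steps most likely to fail:

Step 9. In the basic stage the oxirane may migrate (Payne rearrangement) or be opened at the wrong carbon before the aryloxide has attacked C2; after the switch to acid, a pinacol-type hydride shift or loss of the C2 aryloxy group may outrun ring closure. The fallback separates the two events and caps the carbinol oxygen first. Setting out from 13, O-methylation (KHMDS, MeOTf, THF, −78 °C) would give the methyl ether of 13 F1, which cannot undergo Payne migration. Caesium 3-(benzyloxy)phenoxide (14, Cs2CO3, DMF, 70 °C) would open it at C2 to the isolated 4-methoxy analogue of 15 F2. BF3·OEt2 in CH2Cl2 at −40 °C would then ionise the benzylic methyl ether, the leaving group used in 4-alkoxyflavan electrophiles, and close ring C, coming back to the route at 16.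

Step 7. Enantiofacial discrimination may be poor, or conjugate addition of the peroxide slow, at an enone whose ketone aryl group is twisted out of conjugation by two ortho substituents. The fallback uses reagent-controlled epoxidation of the allylic alcohol instead of the enone. Setting out from 11, Luche reduction (NaBH4, CeCl3·7H2O, MeOH/THF, −40 °C) would give the racemic allylic alcohol F3. Sharpless kinetic resolution (Ti(O-iPr)4, L-(+)-diisopropyl tartrate, TBHP, 4 Å MS, CH2Cl2, −20 °C) should epoxidise its (R)-enantiomer fast and anti-selectively, coming back to the route at 13 with at most half of the material.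

Step 5. Oxidative addition and transmetalation at a bromide flanked by a benzyloxy group and the chromone may be so slow that protodestannylation of the reagent wins. The fallback moves the coupling to the start, where the ortho-formyl group activates the C–Br bond, and carries the acetyl group as its base-stable enol ether. Setting out from 2, Stille coupling (tributyl(1-ethoxyvinyl)stannane, Pd(PPh3)4, toluene, 100 °C, neutral work-up) would give the enol ether aldehyde F4. Claisen–Schmidt condensation with 3 would give the chalcone F5, and the Algar–Flynn–Oyamada reaction the flavonol F6. Benzylation (BnBr, K2CO3, DMF) would come back to the route at 8, now isolated and hydrolysed to 9 as in step 5.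

**Further compounds**

F1 | step 9 | methyl ether of 13 at the carbinol oxygen (configurations as in 13) | O=c1c(OCc2ccccc2)c(-c2cc(OCc3ccccc3)c(OCc3ccccc3)c(OCc3ccccc3)c2[C@H](OC)[C@@H]4O[C@H]4c2ccc(OCc3ccccc3)c(OCc3ccccc3)c2)oc2cc(OCc3ccccc3)ccc12
F2 | step 9 | analogue of 15 with OMe in place of the benzylic OH, 2-OH of the propyl chain free (configurations as in 15) | O=c1c(OCc2ccccc2)c(-c2cc(OCc3ccccc3)c(OCc3ccccc3)c(OCc3ccccc3)c2[C@H](OC)[C@H](O)[C@H](Oc4cccc(OCc3ccccc3)c4)c2ccc(OCc3ccccc3)c(OCc3ccccc3)c2)oc2cc(OCc3ccccc3)ccc12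
F3 | step 7 | racemic (E)-allylic alcohol from 1,2-reduction of 11 | O=c1c(OCc2ccccc2)c(-c2cc(OCc3ccccc3)c(OCc3ccccc3)c(OCc3ccccc3)c2C(O)/C=C/c2ccc(OCc3ccccc3)c(OCc3ccccc3)c2)oc2cc(OCc3ccccc3)ccc12
F4 | step 5 | 3,4,5-tris(benzyloxy)-2-(1-ethoxyvinyl)benzaldehyde | O=Cc1cc(OCc2ccccc2)c(OCc2ccccc2)c(OCc2ccccc2)c1C(=C)OCC
F5 | step 5 | (E)-1-[4-(benzyloxy)-2-hydroxyphenyl]-3-[3,4,5-tris(benzyloxy)-2-(1-ethoxyvinyl)phenyl]prop-2-en-1-one | O=C(/C=C/c1cc(OCc2ccccc2)c(OCc2ccccc2)c(OCc2ccccc2)c1C(=C)OCC)c1ccc(OCc2ccccc2)cc1O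
F6 | step 5 | 7-(benzyloxy)-2-[3,4,5-tris(benzyloxy)-2-(1-ethoxyvinyl)phenyl]-3-hydroxy-4H-chromen-4-one | O=c1c(O)c(-c2cc(OCc3ccccc3)c(OCc3ccccc3)c(OCc3ccccc3)c2C(=C)OCC)oc2cc(OCc3ccccc3)ccc12
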